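(The readings stem from a simulated flask on assumed constants.)

**Bench note.** Leave birch and alder closed and stirring, and add no reagent.

| flask | substrate | reagent | free catalyst | remark | time |
|---|---|---|---|---|---|
| Thursday's | 0.82 M | 0.40 M | 1.7 mM | run made earlier |  |
| Friday's | 0.82 M | 0.62 M | 1.7 mM | run made earlier |  |
| birch | 0.82 M | 0.570 M | 1.7 mM |  | 10 d |
| alder | 0.82 M | 0.860 M | 1.7 mM |  | 10 d |

| run | time / d | substrate / % | product / % |
|---|---|---|---|
| Thursday's | 0.625 | 46.4 | 34.3 |
| Thursday's | 1.67 | 28.8 | 48.5 |
| Thursday's | 3.00 | 29.6 | 48.8 |
| Thursday's | 5.00 | 29.4 | 48.7 |
| Friday's | 0.417 | 60.3 | 24.8 |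
| Friday's | 0.833 | 33.6 | 43.1 |
| Friday's | 2.00 | 8.2 | 75.9 |
| Friday's | 5.00 | 9.1 | 75.5 |

(standard deviation of a reading: 0.5 percentage points)

1. part of the substrate that has reacted at the end, birch
2. part of the substrate that has reacted at the end, alder
3. what raising the concentration of reagent from its lowest to its highest value here does to the part of the substrate that has reacted (changes below 5 percentage points count as none) (no change / it falls / it rises)

- what has gone from substrate into another species counts as reacted, even if it can come back

**The zero.** I count from the equal charge, one reagent per substrate. Thursday's last product reading is 0.399 M, about its reagent charge of 0.40 M, so reagent is the limiting reagent there. Yet 21.9% of Thursday's substrate is unseen, far more than the catalyst charge of 1.7 mM.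

**The constant.** I take the unseen part as idle adduct, substrate tied to a released group, one group per product. Thursday's plateau then reads 3.39 /M, and Friday's reads 3.43 /M. This is the tie constant: [idle adduct] over [substrate][released group].

**What comes.** Birch stands below the zero, at 0.695 equivalents. Its 0.250 M of substrate that cannot become product splits into 0.147 M of adduct and the rest free, so I expect 87.5% reacted, adduct counted as reacted. Alder stands above the zero, at 1.05 equivalents, so I expect its adduct to give substrate back to reagent. The forecast says 87.5% (85.5% to 89.5%) for birch and 99% (96% to 100%) for alder; on the trend, it rises. Its ground: "The reagent sets the final product".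

**The result.** Birch gives 87.6% and alder >99.9%, a change of 12 percentage points: it rises. Alder ends with 4.67% of its reagent free, birch with 0%.

    substrate + free catalyst → catalyst intermediate A (k = 79.5 /M/h)
    catalyst intermediate A ⇌ catalyst intermediate B (K = 1.60, k = 1540 /h)
    reagent + catalyst intermediate B → catalyst intermediate C (k = 1980 /M/h)
    catalyst intermediate C → catalyst intermediate D (k = 20.0 /h)
    catalyst intermediate D → released group + catalyst intermediate E (k = 1650 /h)
    catalyst intermediate E → free catalyst + product (k = 67.7 /h)
    substrate + released group ⇌ idle adduct, settled at all times (K = 3.40 /M)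

**Constant reused.** In birch, the constant with 12% substrate and 0.423 M released group gives 17.8% adduct; the flask holds 17.9%. With 2.0 M substrate in alder's recipe, 29% substrate and 0.292 M released group give 28.3%, and that neighbour flask holds 28.4%.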